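Constant through both earlier runs is the reagent charge, and one reckoned quantity turns out nearly constant with it.

| flask | substrate | reagent | remark | time |
|---|---|---|---|---|
| north-east | 0.075 M | 0.125 M | run made earlier |  |
| north | 0.025 M | 0.125 M | run made earlier |  |
| Saturday's | 0.050 M | 0.250 M |  | 3.0 d |
| Wednesday's | 0.050 M | 0.500 M |  | 3.0 d |
| Thursday's | 0.050 M | 0.400 M |  | 3.0 d |
| Tuesday's | 0.050 M | 0.125 M |  | 3.0 d |

| run | time / h | product / % | substrate / % |
|---|---|---|---|
| north-east | 4.00 | 8.6 | 30.6 |
| north-east | 8.00 | 14.1 | 15.7 |
| north-east | 12.0 | 17.0 | 8.6 |
| north-east | 15.0 | 19.8 | 5.9 |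
| north-east | 20.0 | 23.0 | 0 |
| north-east | 25.0 | 25.3 | 1.1 |
| north | 4.00 | 17.9 | 49.4 |
| north | 8.00 | 30.5 | 24.9 |
| north | 12.0 | 39.6 | 12.5 |
| north | 15.0 | 44.0 | 6.6 |
| north | 20.0 | 46.8 | 0.6 |
| north | 25.0 | 50.5 | 0.9 |

(each reading ± 1 percentage point)

1. all flasks from highest to lowest amount of product, in percent of the substrate charged, at 3.0 d (Saturday's / Wednesday's / Thursday's / Tuesday's)
2. the amount of product, in percent of the substrate charged of the flask you put first, at 3.0 d
3. the amount of product, in percent of the substrate charged of the flask you put last, at 3.0 d

At the last readings, at 25.0 h, substrate reads 0.9 % in the north run and 1.1 % in the north-east run, about the scatter of 1 percentage point. Take there the odds of product against the rest of the charge, a selectivity factor, and multiply them by the substrate charge. The north run gives 0.0255 M and the north-east run 0.0254 M, though their charges differ 3.00 times. Their mean, 0.0255 M, a reading that carries their scatter, is taken as the break-even charge: the substrate charge at which, with reagent at 0.125 M and at the time of those last readings, product and the rest of the charge read equal. At that reagent charge, product as a share of the substrate charged is then reckoned as the break-even charge over the sum of break-even charge and substrate charge.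

Tuesday's has that reagent charge, so with substrate at 0.050 M it reckons to 33.8 %. Product still read higher at the last reading of the north run, 46.8 % and then 50.5 %, so this figure is likely to be low for 3.0 d.

The decision concerns the other flasks, which change reagent, held at 0.125 M in both runs. Wednesday's charges 4.00 times Tuesday's reagent. If the break-even charge follows reagent in step, Wednesday's reckons to 67.1 %; if reagent leaves it unmoved, Wednesday's reckons to Tuesday's figure. The reckoning here therefore ranks the flasks by reagent charge, keeps that span open, and charges Wednesday's next, leaving Saturday's and Thursday's until it has been read.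

The forecast gives Wednesday's > Thursday's > Saturday's > Tuesday's, with 67 % first and 36 % last, from “odds ≈ 0.22·[reagent]/[substrate]”, so its first flask stands at the upper end of the span and its last above the 33.8 % reckoned here for Tuesday's.

Wednesday's gives 49.7 % and Tuesday's 36.7 % at 3.0 d, in the order Wednesday's > Thursday's > Saturday's > Tuesday's, and Wednesday's also holds 42.8 % of the substrate charged as homo dimer.

    substrate ⇌ dormant form (K = 5.90, k = 8.30 × 10⁻⁶ s⁻¹)
    substrate + reagent → product, rate k2*[substrate]^0.5*[reagent]^0.5 (k = 6.60 × 10⁻⁶ s⁻¹)
    2 substrate → homo dimer (k = 6.90 × 10⁻⁴ M⁻¹ s⁻¹)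

Read back at 3.0 d, each flask with its own reagent, the break-even charge is 0.0290 M in Tuesday's and 0.0494 M in Wednesday's, a factor of 1.70 for 4.00 times the reagent. Tuesday's value, carried to the neighbour flask with 0.013 M of substrate and all else as in Tuesday's, reckons to 69.0 % of product, and that flask stands at 69.1 %.

(Readings and results stem from a simulated flask for an exercise; scatter was added.)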